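The target is a minor product: at the last reading of both earlier runs it stands well below isomer of the product B, and both runs end far short of full conversion.

| setting | red | ochre | gamma | alpha | theta | eta | beta |
|---|---|---|---|---|---|---|---|
| starting material | 0.011 M | 0.084 M | 0.020 M | 0.030 M | 0.040 M | 0.060 M | 0.10 M |
| free catalyst | 5 mol% | 5 mol% | 5 mol% | 5 mol% | 5 mol% | 5 mol% | 5 mol% |
| remark | run made earlier | run made earlier |  |  |  |  |  |
| time |  |  | 4.0 h | 4.0 h | 4.0 h | 4.0 h | 4.0 h |

| run | time / h | target / % | isomer of the product A / % | isomer of the product B / % |
|---|---|---|---|---|
| red | 0.250 | 1.5 | 1.0 | 6.5 |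
| red | 0.333 | 1.6 | 1.7 | 6.7 |
| red | 0.500 | 1.6 | 2.3 | 7.1 |
| red | 0.833 | 1.6 | 2.7 | 6.7 |
| red | 1.33 | 2.3 | 3.3 | 6.5 |
| red | 2.00 | 1.8 | 3.4 | 6.8 |
| red | 3.00 | 2.3 | 3.5 | 7.1 |
| ochre | 0.250 | 6.4 | 7.2 | 31.7 |
| ochre | 0.333 | 6.6 | 9.3 | 32.4 |
| ochre | 0.500 | 7.1 | 12.2 | 32.6 |
| ochre | 0.833 | 7.8 | 15.3 | 31.0 |
| ochre | 1.33 | 7.8 | 15.3 | 31.4 |
| ochre | 2.00 | 7.8 | 15.2 | 30.5 |
| ochre | 3.00 | 8.0 | 15.5 | 30.9 |

(standard deviation of a reading: 0.3 percentage points)

- the numbers in the tables scatter with a standard deviation of 0.3 percentage points
- "hardly changes" means that all values lie within two and a half points (for a concentration: within two and a half percent of the largest)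

* share of target in all that became target or isomer of the product A or isomer of the product B for gamma, alpha, theta, eta, beta, in this order
* the shape of the row from first to last (hardly changes / rises, then falls / rises all the way / falls, then rises / falls all the way)

At its last reading the red run has converted 12.9% of its charge and the ochre run, with the higher concentration, 54.4%. The split may not. Over its last 3 readings the ochre run gives 14.5% for the target share, target divided by the sum of target and both isomers, a selectivity. It says what fraction of the converted material stands as target. At the first ochre reading the share is already 14.1%, so the two ochre readings of the share differ by 0.4 percentage points.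

Is one number enough? The same reckoning on the red run gives 17.3%, a gap of 2.8 points. That reading is the looser one, since the red target stands at 2.3% with a scatter of 0.3 points. Even if the gap is real and runs evenly with the logarithm of the charge, the row covers 0.792 of that span. The drift is then 2.2 points, which stays inside the band that defines hardly changes. This reckoning therefore puts each flask near 14.5%.

The forecast, a little above this reckoning, gives 15.2% down to 14.6%, shape hardly changes, holding that “the target share is constant”.

The flasks give 14.9%, 14.7%, 14.6%, 14.3% and 14.0%: hardly changes.

    free catalyst → spent catalyst (k = 0.0870 min⁻¹)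
    isomer of the product B + free catalyst ⇌ starting material + free catalyst, rate k2*[free catalyst]*[isomer of the product B] forward; the back reaction follows from the equilibrium constant (k = 11.0 M⁻¹ min⁻¹)
    isomer of the product A ⇌ isomer of the product B (K = 2.00, k = 0.0520 min⁻¹)
    starting material + free catalyst ⇌ target + free catalyst, rate k4*[starting material]*[free catalyst] forward; the back reaction follows from the equilibrium constant (K = 0.450, k = 3.20 M⁻¹ min⁻¹)
    target + free catalyst ⇌ isomer of the product A + free catalyst, rate k5*[free catalyst]*[target] forward; the back reaction follows from the equilibrium constant (K = 1.80, k = 12.0 M⁻¹ min⁻¹)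

Multiplied by the fraction converted, the ochre share gives beta 8.44% of its charge as target, against 8.13% in the flask, and gamma 2.97%, against 3.04%. In gamma the free catalyst has a half-life of 0.13 h by its loss to spent catalyst, far shorter than the 3.6 h of starting material by the forward making of target alone, reckoned with the concentrations as charged. Gamma holds 80% of its starting material at 4.00 h and the same 79.6% at 40.0 h.

The numbers in the tables were computed with made-up constants, noise included.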